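The spiro carbon (C1 of the isoindolinone, C2' of the naphtho[1,8-bc]furan) carries N, O and two aryl groups, so it is at the acyl oxidation level and is traced back to the naphthoyl carbonyl of an unsymmetrical imide. That imide arises by N-acylation of a 2-iodo-3-methoxybenzamide with a peri-fused naphtholactone, which also liberates the peri oxygen. In the key step iodine–magnesium exchange at the ring A carbon lying between the methoxy-bearing carbon and the carbonyl-bearing carbon triggers a Parham-type addition to the naphthoyl carbonyl: the most hindered aryl–carbon bond and the lactam ring form together. A chiral phosphoric acid then closes the naphthofuran ring through the N-acyliminium ion and sets the spiro stereocentre.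

Key step: step 11

Remark: enoate 3 and acid 4 are carried as E/Z mixtures (E drawn), and the spiro N,O-ketal is assumed to hold its configuration under neutral or buffered conditions, so acid and strong base are avoided after step 12.

Step 1
Reactants: 1 1-(4-methoxyphenyl)propan-2-one; 2 triethyl phosphonoacetate
Product: 3 ethyl (E)-4-(4-methoxyphenyl)-3-methylbut-2-enoate
Conditions: NaH, THF, 0 °C to reflux
Reagents that add atoms: none
Why: Horner–Wadsworth–Emmons olefination of the ketone by the stabilised phosphonate anion should give the trisubstituted enoate, whose double-bond isomers all converge in step 3.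

Step 2
Reactants: 3 ethyl (E)-4-(4-methoxyphenyl)-3-methylbut-2-enoate
Product: 4 (E)-4-(4-methoxyphenyl)-3-methylbut-2-enoic acid
Conditions: NaOH, EtOH/H2O, 80 °C; then HCl
Reagents that add atoms: sodium hydroxide, [Na+].[OH-]
Why: Plain saponification of an unhindered ethyl ester.

Step 3
Reactants: 4 (E)-4-(4-methoxyphenyl)-3-methylbut-2-enoic acid
Product: 6 7-methoxy-3-methylnaphthalen-1-yl acetate, via 7-methoxy-3-methylnaphthalen-1-ol 5 (not isolated)
Conditions: Ac2O, NaOAc, 140 °C
Reagents that add atoms: acetic anhydride, CC(=O)OC(C)=O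
Why: Stobbe-type benzannulation, in which the mixed anhydride isomerises under acetate, loses acetic acid to a dienylketene and closes by 6π-electrocyclisation (formally an intramolecular Friedel–Crafts acylation) onto either of the two equivalent ortho positions, and the naphthol is acetylated in the flask.

Step 4
Reactants: 6 7-methoxy-3-methylnaphthalen-1-yl acetate
Product: 7 8-bromo-7-methoxy-3-methylnaphthalen-1-yl acetate
Conditions: NBS, MeCN, 0 °C to rt, dark
Reagents that add atoms: N-bromosuccinimide, O=C1CCC(=O)N1Br
Why: Electrophilic aromatic bromination should go to C8, the alpha position ortho to the strongly donating methoxy group, because the other ring carries only the weakly donating acetoxy and methyl groups.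

Step 5
Reactants: 7 8-bromo-7-methoxy-3-methylnaphthalen-1-yl acetate
Product: 8 8-bromo-7-methoxy-3-methylnaphthalen-1-ol
Conditions: K2CO3 (cat.), MeOH, rt
Reagents that add atoms: none
Why: Base-catalysed transesterification removes the aryl acetate, which would otherwise be attacked by the aryllithium of step 6.

Step 6
Reactants: 8 8-bromo-7-methoxy-3-methylnaphthalen-1-ol
Product: 10 3-methoxy-7-methyl-2H-naphtho[1,8-bc]furan-2-one, via 8-hydroxy-2-methoxy-6-methyl-1-naphthoic acid 9 (not isolated)
Conditions: n-BuLi (2.2 equiv), THF, −78 °C; CO2; then 2 M HCl, 50 °C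
Reagents that add atoms: carbon dioxide, O=C=O
Why: Bromine–lithium exchange on the lithium naphthoxide, carboxylation of the aryllithium and acid-induced peri-lactonisation of the 8-hydroxy-1-naphthoic acid should give the lactone directly.

Step 7
Reactants: 10 3-methoxy-7-methyl-2H-naphtho[1,8-bc]furan-2-one
Product: 11 3-hydroxy-7-methyl-2H-naphtho[1,8-bc]furan-2-one
Conditions: BCl3, CH2Cl2, −78 to 0 °C
Reagents that add atoms: none
Why: Chelation-assisted Lewis acid demethylation cleaves the methyl ether ortho to the lactone carbonyl and leaves the aryl ester intact.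

Step 8
Reactants: 11 3-hydroxy-7-methyl-2H-naphtho[1,8-bc]furan-2-one
Product: 12 7-methyl-3-[(triisopropylsilyl)oxy]-2H-naphtho[1,8-bc]furan-2-one
Conditions: TIPSOTf, 2,6-lutidine, CH2Cl2, 0 °C
Reagents that add atoms: triisopropylsilyl trifluoromethanesulfonate, CC(C)[Si](OS(=O)(=O)C(F)(F)F)(C(C)C)C(C)C
Why: Silylation of the phenol gives a robust triisopropylsilyl ether that withstands the amide anion, the Grignard reagent and carbonate in methanol.

Step 9
Reactants: 13 2-iodo-3-methoxybenzoic acid; 14 2-[(tert-butyldimethylsilyl)oxy]ethan-1-amine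
Product: 16 N-{2-[(tert-butyldimethylsilyl)oxy]ethyl}-2-iodo-3-methoxybenzamide, via acyl imidazole 15 (not isolated)
Conditions: CDI, THF, rt; then 14, 50 °C
Reagents that add atoms: none
Why: Amide coupling through the acyl imidazole is a standard way to acylate a primary amine with an ortho-substituted benzoic acid.

Step 10
Reactants: 16 N-{2-[(tert-butyldimethylsilyl)oxy]ethyl}-2-iodo-3-methoxybenzamide; 12 7-methyl-3-[(triisopropylsilyl)oxy]-2H-naphtho[1,8-bc]furan-2-one
Product: 18 N-{2-[(tert-butyldimethylsilyl)oxy]ethyl}-2-iodo-3-methoxy-N-{6-methyl-8-[(triethylsilyl)oxy]-2-[(triisopropylsilyl)oxy]-1-naphthoyl}benzamide, via sodium naphthoxide of the ring-opened imide 17 (not isolated)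
Conditions: NaH, THF, 0 °C; 12, 0 °C to rt; then TESCl, 0 °C
Reagents that add atoms: chlorotriethylsilane, CC[Si](Cl)(CC)CC
Why: N-acylation of the sodium amidate by the planar, strained aryl ester (acyl transfer with lactone ring opening) is driven by release of the far less basic naphthoxide, which is silylated in the flask so that it cannot re-close the lactone.

Step 11
Reactants: 18 N-{2-[(tert-butyldimethylsilyl)oxy]ethyl}-2-iodo-3-methoxy-N-{6-methyl-8-[(triethylsilyl)oxy]-2-[(triisopropylsilyl)oxy]-1-naphthoyl}benzamide
Product: 21 2-{2-[(tert-butyldimethylsilyl)oxy]ethyl}-3-hydroxy-3-{8-hydroxy-6-methyl-2-[(triisopropylsilyl)oxy]naphthalen-1-yl}-4-methoxyisoindolin-1-one (racemic), via arylmagnesium chloride 19 (not isolated), via magnesium hemiaminal alkoxide 20 (not isolated)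
Conditions: i-PrMgCl·LiCl, THF, −40 to 0 °C; then MeOH, K2CO3, 0 °C
Reagents that add atoms: none
Why: Iodine–magnesium exchange at the iodide flanked by the methoxy and carbonyl groups should give arylmagnesium 19, whose carbanionic carbon adds to the naphthoyl carbonyl (Parham-type cyclisation of a haloaryl imide, the closest known reaction) to form the aryl–carbon bond and the lactam ring in one event. The lactam ring closes in a 5-exo-trig mode onto a carbonyl that must twist out of amide conjugation to be reached and is thereby activated. The new hemiaminal stereocentre forms without control, as a racemate and as rotamers about the C–naphthyl bond, which is of no consequence because step 12 planarises this carbon. The step needs exchange to outrun addition of i-PrMgCl to the imide, which the aryl iodide, its chelating neighbours and the low temperature should secure; attack on the naphthoyl rather than the benzoyl carbonyl is enforced by geometry, since the latter sits on the carbanion's own ring. Regiochemistry on ring A is fixed by the position of iodine, and the triethylsilyl group keeps the peri oxygen from re-forming the lactone until the bond is made, after which carbonate in methanol frees that oxygen for step 12.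

Step 12
Reactants: 21 2-{2-[(tert-butyldimethylsilyl)oxy]ethyl}-3-hydroxy-3-{8-hydroxy-6-methyl-2-[(triisopropylsilyl)oxy]naphthalen-1-yl}-4-methoxyisoindolin-1-one (racemic)
Product: 23 (S)-2-{2-[(tert-butyldimethylsilyl)oxy]ethyl}-7-methoxy-7'-methyl-3'-[(triisopropylsilyl)oxy]spiro[isoindoline-1,2'-naphtho[1,8-bc]furan]-3-one, via N-acyliminium phosphate ion pair 22 (not isolated)
Conditions: TRIP (10 mol %), 4 Å MS, PhMe, −20 °C
Reagents that add atoms: none
Why: Chiral phosphoric acid catalysed N-acyliminium spiro-N,O-ketalisation, in which 3,3'-bis(2,4,6-triisopropylphenyl)-1,1'-binaphthyl-2,2'-diyl hydrogen phosphate ionises the hemiaminal to ion pair 22 with the naphthyl ring perpendicular to the iminium plane, and the phosphate, hydrogen-bonded to the peri hydroxyl, selects which rotamer about the C–naphthyl bond (hence which face) closes by 5-exo-trig O-attack and so sets the spiro centre; the catalyst antipode that delivers the (S)-silyl ether is fixed by a test reaction.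

Step 13
Reactants: 23 (S)-2-{2-[(tert-butyldimethylsilyl)oxy]ethyl}-7-methoxy-7'-methyl-3'-[(triisopropylsilyl)oxy]spiro[isoindoline-1,2'-naphtho[1,8-bc]furan]-3-one
Product: 24 (R)-3'-hydroxy-2-(2-hydroxyethyl)-7-methoxy-7'-methylspiro[isoindoline-1,2'-naphtho[1,8-bc]furan]-3-one
Conditions: TBAF, AcOH (1:1), THF, 0 °C
Reagents that add atoms: none
Why: Buffered fluoride desilylation removes both silyl ethers without touching the N,O-ketal, and the descriptor changes from S to R only because the CIP priorities change when silicon is replaced by hydrogen.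

Compound list
1 | 1-(4-methoxyphenyl)propan-2-one | COc1ccc(CC(C)=O)cc1 | starting material
2 | triethyl phosphonoacetate | CCOC(=O)CP(=O)(OCC)OCC | starting material
3 | ethyl (E)-4-(4-methoxyphenyl)-3-methylbut-2-enoate | CCOC(=O)/C=C(C)/Cc1ccc(OC)cc1 | intermediate
4 | (E)-4-(4-methoxyphenyl)-3-methylbut-2-enoic acid | OC(=O)/C=C(C)/Cc1ccc(OC)cc1 | intermediate
5 | 7-methoxy-3-methylnaphthalen-1-ol (not isolated) | COc1ccc2cc(C)cc(O)c2c1 | intermediate
6 | 7-methoxy-3-methylnaphthalen-1-yl acetate | COc1ccc2cc(C)cc(OC(C)=O)c2c1 | intermediate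
7 | 8-bromo-7-methoxy-3-methylnaphthalen-1-yl acetate | COc1ccc2cc(C)cc(OC(C)=O)c2c1Br | intermediate
8 | 8-bromo-7-methoxy-3-methylnaphthalen-1-ol | COc1ccc2cc(C)cc(O)c2c1Br | intermediate
9 | 8-hydroxy-2-methoxy-6-methyl-1-naphthoic acid (not isolated) | COc1ccc2cc(C)cc(O)c2c1C(=O)O | intermediate
10 | 3-methoxy-7-methyl-2H-naphtho[1,8-bc]furan-2-one | COc1ccc2cc(C)cc3OC(=O)c1c23 | intermediate
11 | 3-hydroxy-7-methyl-2H-naphtho[1,8-bc]furan-2-one | Oc1ccc2cc(C)cc3OC(=O)c1c23 | intermediate
12 | 7-methyl-3-[(triisopropylsilyl)oxy]-2H-naphtho[1,8-bc]furan-2-one | CC(C)[Si](Oc1ccc2cc(C)cc3OC(=O)c1c23)(C(C)C)C(C)C | intermediate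
13 | 2-iodo-3-methoxybenzoic acid | COc1cccc(C(=O)O)c1I | starting material
14 | 2-[(tert-butyldimethylsilyl)oxy]ethan-1-amine | NCCO[Si](C)(C)C(C)(C)C | starting material
15 | (1H-imidazol-1-yl)(2-iodo-3-methoxyphenyl)methanone (not isolated) | COc1cccc(C(=O)n2ccnc2)c1I | intermediate
16 | N-{2-[(tert-butyldimethylsilyl)oxy]ethyl}-2-iodo-3-methoxybenzamide | COc1cccc(C(=O)NCCO[Si](C)(C)C(C)(C)C)c1I | intermediate
17 | sodium 8-[N-{2-[(tert-butyldimethylsilyl)oxy]ethyl}-N-(2-iodo-3-methoxybenzoyl)carbamoyl]-3-methyl-7-[(triisopropylsilyl)oxy]naphthalen-1-olate (not isolated) | COc1cccc(C(=O)N(CCO[Si](C)(C)C(C)(C)C)C(=O)c2c(O[Si](C(C)C)(C(C)C)C(C)C)ccc3cc(C)cc([O-])c23)c1I.[Na+] | intermediate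
18 | N-{2-[(tert-butyldimethylsilyl)oxy]ethyl}-2-iodo-3-methoxy-N-{6-methyl-8-[(triethylsilyl)oxy]-2-[(triisopropylsilyl)oxy]-1-naphthoyl}benzamide | COc1cccc(C(=O)N(CCO[Si](C)(C)C(C)(C)C)C(=O)c2c(O[Si](C(C)C)(C(C)C)C(C)C)ccc3cc(C)cc(O[Si](CC)(CC)CC)c23)c1I | intermediate
19 | arylmagnesium chloride from 18, magnesium in place of iodine (not isolated) | COc1cccc(C(=O)N(CCO[Si](C)(C)C(C)(C)C)C(=O)c2c(O[Si](C(C)C)(C(C)C)C(C)C)ccc3cc(C)cc(O[Si](CC)(CC)CC)c23)c1[Mg]Cl | intermediate
20 | chloromagnesium alkoxide of the cyclised hemiaminal, peri oxygen still triethylsilylated (not isolated) | COc1cccc2c1C(O[Mg]Cl)(c1c(O[Si](C(C)C)(C(C)C)C(C)C)ccc3cc(C)cc(O[Si](CC)(CC)CC)c13)N(CCO[Si](C)(C)C(C)(C)C)C2=O | intermediate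
21 | 2-{2-[(tert-butyldimethylsilyl)oxy]ethyl}-3-hydroxy-3-{8-hydroxy-6-methyl-2-[(triisopropylsilyl)oxy]naphthalen-1-yl}-4-methoxyisoindolin-1-one (racemic) | COc1cccc2c1C(O)(c1c(O[Si](C(C)C)(C(C)C)C(C)C)ccc3cc(C)cc(O)c13)N(CCO[Si](C)(C)C(C)(C)C)C2=O | intermediate
22 | N-acyliminium cation of the ion pair, chiral phosphate counter-ion not drawn (not isolated) | COc1cccc2c1C(c1c(O[Si](C(C)C)(C(C)C)C(C)C)ccc3cc(C)cc(O)c13)=[N+](CCO[Si](C)(C)C(C)(C)C)C2=O | intermediate
23 | (S)-2-{2-[(tert-butyldimethylsilyl)oxy]ethyl}-7-methoxy-7'-methyl-3'-[(triisopropylsilyl)oxy]spiro[isoindoline-1,2'-naphtho[1,8-bc]furan]-3-one | COc1cccc2c1[C@@]1(Oc3cc(C)cc4ccc(O[Si](C(C)C)(C(C)C)C(C)C)c1c34)N(CCO[Si](C)(C)C(C)(C)C)C2=O | intermediate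
24 | (R)-3'-hydroxy-2-(2-hydroxyethyl)-7-methoxy-7'-methylspiro[isoindoline-1,2'-naphtho[1,8-bc]furan]-3-one | COc1cccc2c1[C@@]1(Oc3cc(C)cc4ccc(O)c1c34)N(CCO)C2=O | target

Total step count: 13. Longest linear sequence: 12 steps (steps 1 to 8 and 10 to 13, from 1); step 9 is a one-step side branch.

Steps most likely to fail

1. Step 11. The exchange reagent may add to the imide carbonyls, or the arylmagnesium may be protonated before it reaches the naphthoyl carbonyl, which is flanked by two oxygen substituents (net deiodination). The fallback is a nickel-catalysed reductive cyclisation of the aryl iodide onto the carbonyl, which avoids a free carbanion. It sets out from 18: NiBr2(dme) (10 mol %), 2,2'-bipyridine, Zn dust, DMF, rt, in which zerovalent nickel formed in the flask inserts into the C–I bond and the arylnickel adds across the naphthoyl C=O, should give the triethylsilyl-protected hydroxylactam F1. K2CO3 in MeOH then removes the triethylsilyl group, and the sequence comes back to the route at 21.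

2. Step 12. Facial discrimination in the ion pair may be poor, the product may lose enantiopurity by re-ionising under the acid, and the side-chain silyl ether oxygen may capture the cation. The fallback is ring closure without induction followed by resolution. It sets out from 21: camphorsulfonic acid (cat.), 4 Å MS, CH2Cl2 should give the racemic spiro N,O-ketal F2. Preparative chromatography on a chiral stationary phase separates the enantiomers, and the (S)-enantiomer is 23, where the route is rejoined. The unwanted enantiomer is racemised with the same acid and recycled.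

3. Step 10. Acyl transfer from the lactone may stop short or reverse (the naphthoxide re-closing the lactone) before silylation, so that the silyl chloride traps the amidate instead. The fallback is a stepwise imide synthesis with the peri oxygen protected before N-acylation. It sets out from 12 and 14: aminolysis of the lactone (THF, rt) should give N-{2-[(tert-butyldimethylsilyl)oxy]ethyl}-8-hydroxy-6-methyl-2-[(triisopropylsilyl)oxy]-1-naphthamide F3, and TESCl with imidazole converts it into its 8-triethylsilyl ether F4. Acid 13 is converted with (COCl)2 and cat. DMF into 2-iodo-3-methoxybenzoyl chloride F5. Deprotonation of F4 with NaHMDS and N-acylation with F5 comes back to the route at 18.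

Further compounds
F1 | step 11 | 2-{2-[(tert-butyldimethylsilyl)oxy]ethyl}-3-hydroxy-4-methoxy-3-{6-methyl-8-[(triethylsilyl)oxy]-2-[(triisopropylsilyl)oxy]naphthalen-1-yl}isoindolin-1-one (racemic) | COc1cccc2c1C(O)(c1c(O[Si](C(C)C)(C(C)C)C(C)C)ccc3cc(C)cc(O[Si](CC)(CC)CC)c13)N(CCO[Si](C)(C)C(C)(C)C)C2=O
F2 | step 12 | racemic 2-{2-[(tert-butyldimethylsilyl)oxy]ethyl}-7-methoxy-7'-methyl-3'-[(triisopropylsilyl)oxy]spiro[isoindoline-1,2'-naphtho[1,8-bc]furan]-3-one | COc1cccc2c1C1(Oc3cc(C)cc4ccc(O[Si](C(C)C)(C(C)C)C(C)C)c1c34)N(CCO[Si](C)(C)C(C)(C)C)C2=O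
F3 | step 10 | N-{2-[(tert-butyldimethylsilyl)oxy]ethyl}-8-hydroxy-6-methyl-2-[(triisopropylsilyl)oxy]-1-naphthamide | CC(C)[Si](Oc1ccc2cc(C)cc(O)c2c1C(=O)NCCO[Si](C)(C)C(C)(C)C)(C(C)C)C(C)C
F4 | step 10 | N-{2-[(tert-butyldimethylsilyl)oxy]ethyl}-6-methyl-8-[(triethylsilyl)oxy]-2-[(triisopropylsilyl)oxy]-1-naphthamide | CC(C)[Si](Oc1ccc2cc(C)cc(O[Si](CC)(CC)CC)c2c1C(=O)NCCO[Si](C)(C)C(C)(C)C)(C(C)C)C(C)C
F5 | step 10 | 2-iodo-3-methoxybenzoyl chloride | COc1cccc(C(Cl)=O)c1I
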